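## Structural features

Wailupemycin H is an unsymmetrical methylenebis(4-hydroxy-2-pyrone): one CH2 joins C3 of pyrone A to C3 of pyrone B. Pyrone A carries at C6 the methine C4 of an 8-hydroxy-1-tetralone whose C3 is a tertiary carbinol bearing phenyl. Pyrone B carries at C6 the C1 of a 4,5-dihydroxy-2-phenylnaphthalene, which is the same carbon unit after loss of water and aromatisation. The only stereocentres are the adjacent C3 and C4 of the tetralone; read from the target string they are 3R and 4S, with the hydroxyl cis to pyrone A and the phenyl trans to it.

The tetralone is a β-hydroxy ketone with a tertiary, benzylic carbinol next to a doubly activated C4–H. Acid or base can dehydrate it to the naphthalene, and base can reopen C3–C4 by retro-aldol cleavage. The 4-hydroxypyrones are vinylogous acids, nucleophilic at C3, and the peri-dihydroxynaphthalene is air-sensitive.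

The difficulty is twofold: setting C3 and C4 (absolute and relative) in a ring one elimination away from an arene, and joining two different pyrones through one carbon without a statistical mixture. The plan exploits the fact that C3–C4 links a former benzoyl carbon to the methylene between the arene and C6 of pyrone A. One achiral aryl 1,3-diketone bearing a pyronylmethyl group therefore holds the skeleton of both halves: closure without loss of water gives the tetralone, closure with loss of water gives the naphthalene.

One design point is settled here: the cyclisation substrate carries the phenol as a benzyl ether. A free ortho-hydroxyl would compete for the benzoyl carbon (cyclic hemiketal, then flavone) and add an acidic proton. The ether costs no step because the hydrogenolysis that frees the pyrone hydroxyl removes it too.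

## Logic of the disconnections

**18 ⇒ 12 + 15 (through 17 and 16).** The two C–C bonds from the bridge carbon to C3 of pyrone A and C3 of pyrone B are cut; the bridge carbon goes to an iminium form of formaldehyde. C3 of a 4-hydroxy-2-pyrone is the nucleophilic carbon of a vinylogous acid, and a methylene between two such carbons is the trace of a Mannich or Knoevenagel step followed by a Michael addition. The target falls into two halves of nearly equal size, neither needing protection, and no stereocentre is formed or touched. The forward step must not be statistical: one partner is activated first (16, then 17) and the other is used in excess. 12 is activated because it has a single strongly nucleophilic carbon, whereas 15 also has naphthol positions.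

**15 ⇒ 14 ⇒ 10 (through 13).** Two O–benzyl bonds are cut. Then the C1–C2 bond of the naphthalene is read, with water added back, as the bond between the methylene carbon and the benzoyl carbon of 10. 15 is achiral, so it should branch off before any asymmetric step and consume no enantioenriched material. Both halves of 18 then share every step up to 10. The forward step only asks for complete dehydration, the direction the system prefers.

**12 ⇒ 11.** Two O–benzyl bonds are cut (aryl ether at C8, vinylogous ester on pyrone A). One protecting group serves both oxygens and leaves by hydrogenolysis at neutrality, the only mode that neither dehydrates the aldol with acid nor cleaves it with base. The gain is a cyclisation product without acidic O–H. The forward step must spare the tertiary benzylic C–O bond, the aryl ketone and the pyrone double bonds.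

**11 ⇒ 10.** The C3–C4 bond is cut. C3 is a benzoyl carbon in disguise, and C4 is a methylene acidified by the arene and, through C6=C5 and C4=C3, by the pyrone carbonyl. The ring and both stereocentres vanish and 10 is achiral. The forward step must control two prochiral faces with a catalyst, work although the 1,3-diketone is more acidic than the methylene, and stop before dehydration. It must also run under kinetic control, because reopening of the bond returns achiral 10.

**10 ⇒ 8 + 9.** The bond between the acetyl α-carbon and the benzoyl carbon is cut (Claisen-type acylation). Seven carbons and the acidic diketone are removed, so the diketone enters last. The forward step must acylate the acetyl carbon and not the more acidic methylene between arene and pyrone. Soft enolisation meets this, because the Lewis acid on the ketone oxygen selects the site of deprotonation. Intramolecular acyl transfer from a phenol ester (Baker–Venkataraman) is not open, since the phenol is an ether.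

**8 ⇒ 3 + 5 (through 7 and 6).** The aryl–CH2 bond is cut. Both partners are at most two steps from commercial materials, and the methyl group of 5 can be metalated directly. The forward Negishi coupling must tolerate the acetyl group and occur at the exocyclic carbon. Making the zinc reagent by deprotonation avoids a radical bromination that would also attack the benzylic C–H bonds of the ether. An ether on the phenol avoids protonolysis of the organozinc.

**3 ⇒ 2 ⇒ 1, and 5 ⇒ 4.** The O–S bond of the triflate and the O–benzyl bonds are cut, leading to two commercial compounds. The forward steps must differentiate the two hydroxyls of 1; after the first alkylation the second hydroxyl is hydrogen-bonded to the acetyl group. They must also alkylate 4 on the 4-oxygen.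

## Other disconnections considered

**Alternative 1:**
- **Cut:** the O1–C6 bonds of pyrone A and pyrone B at once, back to A1. A1 is a di-tert-butyl 2,4-diacylpentanedioate in which each acyl group is an ynone; one alkyne ends on C4 of the silylated tetralone, the other on C1 of the silylated naphthalene.
- **Forward key step:** a cationic monovalent gold complex such as Ph3PAuNTf2 would activate both alkynes. Each tert-butyl ester carbonyl oxygen would add to the alkyne carbon remote from the ketone (6-endo-dig). Loss of the tert-butyl groups would give both 4-hydroxypyrones of A2, and desilylation would follow.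
- **In its favour:** the cyclisation is a well-established reaction type under neutral conditions, and on reliability of the key step itself it is the better of the two plans. The bridge carbon is already part of the open chain, so the two halves can be joined by stepwise C-alkylation of two different β-keto esters; this is at least the equal of the iminium-based union.
- **Against it here:**
  - It creates no stereocentre. C3 and C4 must exist beforehand in a 4-alkynyl tetralone for which no simple asymmetric entry is apparent.
  - In A1 the C4–H is benzylic, propargylic and vinylogously α to the ynone carbonyl, so epimerisation or allene formation threatens.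
  - The homopropargylic silyloxy oxygen at C3 could compete for the activated alkyne in a 5-endo mode.
  - Four silyl ethers must leave an elimination-prone product.
- **Comparison:**
  - Structure: the chosen plan takes both pyrone rings from 4; the alternative builds rings that can be bought.
  - Mechanism: better precedent for the alternative, but the stereochemical problem stays unsolved.
  - Step economy: clearly longer.

**Alternative 2:**
- **Cut:** N4a–N8a and N1–N2 of the naphthalene (naphthalene numbering), back to an open-chain precursor of the kind A3. In A3 the phenyl 1,3-diketone is masked as a 3-phenylisoxazole, and a β-methoxy ketone segment supplies the three unsubstituted ring carbons.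
- **Forward key step:** Mo(CO)6 would cleave the N–O bond and hydrolysis would unmask the diketone. Mild base would condense the inner methylene of the triketone with the isolated ketone, with dehydration and loss of the methoxy group, to give A4. The new benzylic methylene of A4 would then condense with the benzoyl carbonyl to give A5.
- **In its favour:** it follows the biosynthetic order of events and needs neither a preformed arene nor a palladium coupling; on that point it is the better. Its second closure forms the same bond as the chosen key step, so on mechanism the two are equal for that bond.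
- **Against it here:**
  - It delivers only the achiral half, in the dehydrated state. Nothing stops A4 at the aldol stage or controls its configuration, so the stereogenic half would still need the chosen key step.
  - The chain offers competing closures: pyranone and resorcinol formation, and addition of the freed phenol of A4 to the diketone toward a flavone.
  - A3 needs a multistep assembly.
- **Comparison:**
  - Structure: equal endpoint; A5 differs from 14 only by one benzyl group.
  - Mechanism: equal for the last bond, less controlled before it.
  - Step economy: worse, since 14 is one step from the shared intermediate 10.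

**Alternative 3:**
- **Cut:** C3–C4 and O1–C2 of pyrone A, separating the tetralone dioxinone A6 from the bis(trimethylsilyl) ketene acetal A8 of the naphthalene half.
- **Forward key step:** heating A6 (about 110 °C) would open the dioxinone to the acylketene A7. A7 would react as a 1-oxadiene with A8 in a [4+2] sense. Loss of one silyloxy group would close pyrone A and give A9; desilylation and debenzylation would follow.
- **In its favour:** the plan is fully convergent. The bridge carbon belongs to A8, so the union is unambiguous and no naphthol carbon can interfere; on this point it is better than the chosen plan. The cycloaddition is a known route to 4-hydroxypyrones and is the equal or better in precedent.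
- **Against it here:**
  - In A7 the stereocentre C4 is α to a ketone and β to the silyloxy group. At the temperature of the ring opening, enolisation would epimerise it and β-elimination would lead to the naphthalene.
  - The stereocentres again come from elsewhere, and A6 would itself need an asymmetric closure of the same C3–C4 bond on a less acidic methylene.
  - A silyl ether and four benzyl ethers require two deprotection operations.
- **Comparison:**
  - Structure: better control of the bridge; worse match of conditions to the fragile dyad.
  - Mechanism: thermal and robust in itself.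
  - Step economy: poorer.

Key step: step 6

Assumption: neutral 10 is taken to close to 11 with a favourable equilibrium, as the stability of the unprotected hydroxytetralone pyrone as a natural congener suggests; the sense of induction in step 6 is taken to be selectable between the quinidine- and the quinine-derived catalyst.

## Route

Step 1
Reactants: 1 acetophenone 2,6-dihydroxyacetophenone
Product: 2 benzyl ether 1-[2-(benzyloxy)-6-hydroxyphenyl]ethan-1-one
Conditions: BnBr (1.05 equiv), K2CO3, acetone, reflux
Reagents that add atoms: benzyl bromide, BrCc1ccccc1
Why: Williamson ether synthesis; after the first alkylation the remaining hydroxyl is held in the hydrogen bond to the acetyl oxygen and reacts much more slowly, so one equivalent of halide should give the mono-ether.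

Step 2
Reactants: 2 benzyl ether 1-[2-(benzyloxy)-6-hydroxyphenyl]ethan-1-one
Product: 3 aryl triflate 2-acetyl-3-(benzyloxy)phenyl trifluoromethanesulfonate
Conditions: Tf2O, pyridine, CH2Cl2, 0 °C
Reagents that add atoms: trifluoromethanesulfonic anhydride, O=S(=O)(OS(=O)(=O)C(F)(F)F)C(F)(F)F
Why: O-sulfonylation of the only remaining nucleophile, the chelated phenol; the triflate is the coupling handle and no acidic O–H is left for the organozinc of step 4.

Step 3
Reactants: 4 pyrone 4-hydroxy-6-methyl-2H-pyran-2-one
Product: 5 benzyl pyrone 4-(benzyloxy)-6-methyl-2H-pyran-2-one
Conditions: BnBr, K2CO3, DMF, 60 °C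
Reagents that add atoms: benzyl bromide, BrCc1ccccc1
Why: O-alkylation of the vinylogous acid at the 4-oxygen; the known minor competitors (C3-benzylation, alkylation at the 2-oxygen) are separable by chromatography.

Step 4
Reactants: 5 benzyl pyrone 4-(benzyloxy)-6-methyl-2H-pyran-2-one; 3 aryl triflate 2-acetyl-3-(benzyloxy)phenyl trifluoromethanesulfonate
Product: 8 ketone 6-[2-acetyl-3-(benzyloxy)benzyl]-4-(benzyloxy)-2H-pyran-2-one, via lithio pyrone 6 (not isolated), via zinc reagent 7 (not isolated)
Conditions: 5 (2 equiv), LiN(SiMe3)2, THF, −78 °C; ZnCl2, −78 to 0 °C; then 3, Pd(OAc)2 (5 mol %), SPhos (10 mol %), THF, 50 °C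
Reagents that add atoms: none
Why: Deprotonative metalation of the 6-methyl group, transmetalation to zinc and Negishi cross-coupling with the aryl triflate; zinc enolate-type reagents are known to couple with aryl electrophiles that carry enolisable ketones, and bond formation at the exocyclic carbon keeps the pyrone ring intact. Direct metalation replaces a radical bromination that would not spare the benzylic C–H bonds of the ether.

Step 5
Reactants: 8 ketone 6-[2-acetyl-3-(benzyloxy)benzyl]-4-(benzyloxy)-2H-pyran-2-one; 9 benzoyl chloride
Product: 10 triketone 1-[2-(benzyloxy)-6-{[4-(benzyloxy)-2-oxo-2H-pyran-6-yl]methyl}phenyl]-3-phenylpropane-1,3-dione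
Conditions: MgBr2·OEt2 (2.5 equiv), i-Pr2NEt (3 equiv), CH2Cl2, 0 °C to rt; cold 1 M HCl work-up
Reagents that add atoms: none
Why: Claisen-type C-acylation by soft enolisation: MgBr2 on the acetyl oxygen lets the amine remove an α-proton, the magnesium enolate is C-benzoylated, and the product rests as the unreactive magnesium diketonate until the cold acidic work-up, so 10 never meets free base. The amine alone is too weak to ionise the methylene between arene and pyrone, which a strong base would deprotonate first.

Step 6
Reactants: 10 triketone 1-[2-(benzyloxy)-6-{[4-(benzyloxy)-2-oxo-2H-pyran-6-yl]methyl}phenyl]-3-phenylpropane-1,3-dione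
Product: 11 aldol adduct (3R,4S)-8-(benzyloxy)-4-[4-(benzyloxy)-2-oxo-2H-pyran-6-yl]-3-hydroxy-3-phenyl-3,4-dihydronaphthalen-1(2H)-one
Conditions: quinidine- or quinine-derived squaramide–tertiary amine catalyst (N-aryl = 3,5-(CF3)2C6H3; 10 mol %) of the handedness that delivers the (3R,4S) adduct, toluene (0.02 M), 0 °C; AcOH quench
Reagents that add atoms: none
Why: Proposed new method: the quinuclidine nitrogen removes a proton from the methylene between the arene and C6 of the pyrone, the ammonium–trienolate pair is held by the squaramide N–H bonds against the keto form of the benzoyl carbonyl, and the methylene carbon adds to that carbonyl to form C3–C4, after which proton return from the ammonium gives the tertiary alcohol and frees the catalyst; the closest known reaction types are the direct vinylogous aldol additions of butenolides and related dienolate precursors to activated ketones under bifunctional amine–hydrogen-bond-donor catalysis and the base-mediated intramolecular aldol closures of polyketide-type polyketones. The 1,3-diketone is the more acidic site and buffers the medium, so the reacting carbanion is a minor species in fast equilibrium and the product never meets a base stronger than the substrate enolate. The one ring that closes does so in the 6-(enolexo)-exo-trig mode; attack on the aryl ketone would need a four-membered ring, and the benzyl ether keeps the phenol oxygen from adding to the benzoyl carbon. C3 (R) and C4 (S) are both fixed in the same bond-forming transition state by the chiral ion pair, which selects one face of the ketone and one face of the trienolate carbon; the sense of induction cannot be predicted and is to be assigned on 11. The cis relation of hydroxyl and pyrone places phenyl and pyrone trans, where both can stand pseudo-axial, clear of each other and of the peri hydrogen, so the favoured transition state should resemble the less strained adduct. The step needs kinetic control, because reopening of C3–C4 would return achiral 10 and erode the enantiomeric purity and E1cB loss of water would lead to 14; a weak base in catalytic amount, low temperature and an acidic quench should secure this, and 11, no longer a 1,3-diketone, is not ionised by the catalyst.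

Step 7
Reactants: 11 aldol adduct (3R,4S)-8-(benzyloxy)-4-[4-(benzyloxy)-2-oxo-2H-pyran-6-yl]-3-hydroxy-3-phenyl-3,4-dihydronaphthalen-1(2H)-one
Product: 12 tetralone pyrone (3R,4S)-3,8-dihydroxy-4-(4-hydroxy-2-oxo-2H-pyran-6-yl)-3-phenyl-3,4-dihydronaphthalen-1(2H)-one
Conditions: H2 (1 atm), 10% Pd/C, EtOAc, rt
Reagents that add atoms: none
Why: Hydrogenolysis of the aryl benzyl ether and of the benzyl vinylogous ester under neutral conditions; without acid the tertiary benzylic alcohol and the doubly benzylic C–H should be spared, the reaction is stopped after uptake of two equivalents of hydrogen, and neither stereocentre is touched.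

Step 8
Reactants: 10 triketone 1-[2-(benzyloxy)-6-{[4-(benzyloxy)-2-oxo-2H-pyran-6-yl]methyl}phenyl]-3-phenylpropane-1,3-dione
Product: 14 naphthol 4-(benzyloxy)-6-[5-(benzyloxy)-4-hydroxy-2-phenylnaphthalen-1-yl]-2H-pyran-2-one, via aldol adduct 13 (not isolated)
Conditions: DBU (1.5 equiv), THF, 50 °C; AcOH
Reagents that add atoms: none
Why: Base-mediated intramolecular aldol condensation across the same bond as in step 6, followed by E1cB loss of water and tautomerisation to the naphthol; the aromatisation that step 6 must avoid is here the driving force, and because 14 is achiral no enantioenriched material is spent on it.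

Step 9
Reactants: 14 naphthol 4-(benzyloxy)-6-[5-(benzyloxy)-4-hydroxy-2-phenylnaphthalen-1-yl]-2H-pyran-2-one
Product: 15 naphthalenediol pyrone 6-(4,5-dihydroxy-2-phenylnaphthalen-1-yl)-4-hydroxy-2H-pyran-2-one
Conditions: H2 (1 atm), 10% Pd/C, EtOAc–MeOH, rt; handled under argon
Reagents that add atoms: none
Why: Hydrogenolysis of both benzyl ethers as in step 7; the peri-dihydroxynaphthalene is oxidisable and is used directly.

Step 10
Reactants: 12 tetralone pyrone (3R,4S)-3,8-dihydroxy-4-(4-hydroxy-2-oxo-2H-pyran-6-yl)-3-phenyl-3,4-dihydronaphthalen-1(2H)-one; 15 naphthalenediol pyrone 6-(4,5-dihydroxy-2-phenylnaphthalen-1-yl)-4-hydroxy-2H-pyran-2-one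
Product: 18 wailupemycin H, via Mannich base 16 (not isolated), via methylene pyrandione 17 (not isolated)
Conditions: 12, [Me2N=CH2]I (1.05 equiv), MeCN, 0 °C to rt; then 15 (1.5 equiv), NaOAc (2 equiv), MeCN–MeOH, 40 °C, argon
Reagents that add atoms: N,N-dimethylmethyleneiminium iodide, C=[N+](C)C.[I-]
Why: Mannich reaction at C3 of pyrone A, the only strongly nucleophilic carbon of 12, then buffered elimination of dimethylamine to the 3-methylene-pyran-2,4-dione and Michael addition of C3 of the pyronate of 15. The stepwise course with 15 in excess avoids the statistical mixture of a one-pot formaldehyde condensation, and the near-neutral medium should leave C3 and C4 of the tetralone untouched.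

## Compound list

1 | 2,6-dihydroxyacetophenone | CC(=O)c1c(O)cccc1O | starting material
2 | 1-[2-(benzyloxy)-6-hydroxyphenyl]ethan-1-one | CC(=O)c1c(O)cccc1OCc1ccccc1 | intermediate
3 | 2-acetyl-3-(benzyloxy)phenyl trifluoromethanesulfonate | CC(=O)c1c(OCc2ccccc2)cccc1OS(=O)(=O)C(F)(F)F | intermediate
4 | 4-hydroxy-6-methyl-2H-pyran-2-one | Cc1cc(O)cc(=O)o1 | starting material
5 | 4-(benzyloxy)-6-methyl-2H-pyran-2-one | Cc1cc(OCc2ccccc2)cc(=O)o1 | intermediate
6 | {[4-(benzyloxy)-2-oxo-2H-pyran-6-yl]methyl}lithium (not isolated) | [Li]Cc1cc(OCc2ccccc2)cc(=O)o1 | intermediate
7 | {[4-(benzyloxy)-2-oxo-2H-pyran-6-yl]methyl}zinc chloride (not isolated) | Cl[Zn]Cc1cc(OCc2ccccc2)cc(=O)o1 | intermediate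
8 | 6-[2-acetyl-3-(benzyloxy)benzyl]-4-(benzyloxy)-2H-pyran-2-one | CC(=O)c1c(OCc2ccccc2)cccc1Cc1cc(OCc2ccccc2)cc(=O)o1 | intermediate
9 | benzoyl chloride | O=C(Cl)c1ccccc1 | starting material
10 | 1-[2-(benzyloxy)-6-{[4-(benzyloxy)-2-oxo-2H-pyran-6-yl]methyl}phenyl]-3-phenylpropane-1,3-dione | O=C(CC(=O)c1ccccc1)c1c(OCc2ccccc2)cccc1Cc1cc(OCc2ccccc2)cc(=O)o1 | intermediate
11 | (3R,4S)-8-(benzyloxy)-4-[4-(benzyloxy)-2-oxo-2H-pyran-6-yl]-3-hydroxy-3-phenyl-3,4-dihydronaphthalen-1(2H)-one | O=C1C[C@](O)(c2ccccc2)[C@@H](c2cc(OCc3ccccc3)cc(=O)o2)c2cccc(OCc3ccccc3)c21 | intermediate
12 | (3R,4S)-3,8-dihydroxy-4-(4-hydroxy-2-oxo-2H-pyran-6-yl)-3-phenyl-3,4-dihydronaphthalen-1(2H)-one | O=C1C[C@](O)(c2ccccc2)[C@@H](c2cc(O)cc(=O)o2)c2cccc(O)c21 | intermediate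
13 | 8-(benzyloxy)-4-[4-(benzyloxy)-2-oxo-2H-pyran-6-yl]-3-hydroxy-3-phenyl-3,4-dihydronaphthalen-1(2H)-one, mixture of stereoisomers (not isolated) | O=C1CC(O)(c2ccccc2)C(c2cc(OCc3ccccc3)cc(=O)o2)c2cccc(OCc3ccccc3)c21 | intermediate
14 | 4-(benzyloxy)-6-[5-(benzyloxy)-4-hydroxy-2-phenylnaphthalen-1-yl]-2H-pyran-2-one | O=c1cc(OCc2ccccc2)cc(-c2c(-c3ccccc3)cc(O)c3c(OCc4ccccc4)cccc23)o1 | intermediate
15 | 6-(4,5-dihydroxy-2-phenylnaphthalen-1-yl)-4-hydroxy-2H-pyran-2-one | O=c1cc(O)cc(-c2c(-c3ccccc3)cc(O)c3c(O)cccc23)o1 | intermediate
16 | (3R,4S)-4-{3-[(dimethylamino)methyl]-4-hydroxy-2-oxo-2H-pyran-6-yl}-3,8-dihydroxy-3-phenyl-3,4-dihydronaphthalen-1(2H)-one (not isolated) | O=C1C[C@](O)(c2ccccc2)[C@@H](c2cc(O)c(CN(C)C)c(=O)o2)c2cccc(O)c21 | intermediate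
17 | (3R,4S)-3,8-dihydroxy-4-(3-methylidene-2,4-dioxo-3,4-dihydro-2H-pyran-6-yl)-3-phenyl-3,4-dihydronaphthalen-1(2H)-one (not isolated) | O=C1C[C@](O)(c2ccccc2)[C@@H](C2=CC(=O)C(=C)C(=O)O2)c2cccc(O)c21 | intermediate
18 | wailupemycin H | O=C1C[C@](O)(c2ccccc2)[C@@H](c2cc(O)c(Cc3c(O)cc(-c4c(-c5ccccc5)cc(O)c5c(O)cccc45)oc3=O)c(=O)o2)c2cccc(O)c21 | target

## Step count and least certain steps

Total step count: 10. Longest linear sequence: 7 steps (steps 1, 2, 4, 5, 6, 7, 10). Step 3 and steps 8–9 are side branches.

**Step 6 (key step, new method).** Three processes are most likely to fail.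
- Ionisation of the methylene may be too slow, because the catalyst is largely occupied by the more acidic diketone.
- Facial selectivity may be poor, because the charge of the trienolate sits on the distant pyrone carbonyl and the chiral ion pair is loosely organised around the reacting carbons.
- Retro-aldol reopening or dehydration may set in if the reaction is pushed.

Fallback with known chemistry, setting out from 10 and returning at 11: 10 is cyclised with a catalytic achiral tertiary amine (Et3N, toluene, 0 °C), the known biomimetic closure mode. The cis adduct is separated from the trans isomers on silica. The racemate is resolved by preparative chromatography on a chiral stationary phase into 11 and its enantiomer (3S,4R)-8-(benzyloxy)-4-[4-(benzyloxy)-2-oxo-2H-pyran-6-yl]-3-hydroxy-3-phenyl-3,4-dihydronaphthalen-1(2H)-one F1. F1 and the trans isomers (part of 13) are not lost: DBU converts them into 14, which the route needs in equal amount.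

**Step 4.** Three processes may interfere.
- Transmetalation or reductive elimination of the stabilised zinc trienolate may be sluggish.
- Proton transfer from the more acidic methylene of product 8 to 7 consumes reagent; this is why two equivalents are used.
- 7 may add to the acetyl group.

Fallback, setting out from 5 and returning at 8: the lithio compound 6 is quenched with Bu3SnCl to give the isolable, neutral stannane 4-(benzyloxy)-6-[(tributylstannyl)methyl]-2H-pyran-2-one F2. F2 is joined to 3 by Stille coupling (Pd(PPh3)4, LiCl, CuI, dioxane, 90 °C), where no basic organometallic is present.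

**Step 5.** Two processes may interfere.
- Enolisation may occur at the methylene between arene and pyrone, which is thermodynamically more acidic, followed by benzoylation there.
- The diketone may be O-benzoylated by excess acid chloride.

Fallback, setting out from 3 and returning at 10: the order of the two C–C bond formations is reversed. 3, which has a single enolisable site, is benzoylated with 9 under the same soft-enolisation conditions to give 3-(benzyloxy)-2-(3-oxo-3-phenylpropanoyl)phenyl trifluoromethanesulfonate F3. F3 is then coupled with 7 (2.2 equiv, the first equivalent being consumed by the acidic diketone proton) under the conditions of step 4, with cold acidic work-up.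

**Step 10.** Three processes may interfere.
- Retro-aldol cleavage or dehydration of the tetralone may occur while it sits as the Mannich base in the presence of amine.
- Homodimer formation may occur if free 12 is still present when 17 forms.
- Naphthol carbons of 15 may be alkylated by 17.

Fallback, setting out from 15 and returning at 18: the roles are exchanged and the activated partner is isolated. 15 is treated with [Me2N=CH2]I to give 6-(4,5-dihydroxy-2-phenylnaphthalen-1-yl)-3-[(dimethylamino)methyl]-4-hydroxy-2H-pyran-2-one F4, which is purified. F4 is warmed with 12 and NaOAc; it loses dimethylamine to 6-(4,5-dihydroxy-2-phenylnaphthalen-1-yl)-3-methylidene-2H-pyran-2,4(3H)-dione F5, which is trapped by C3 of 12. The sensitive half then only meets the Michael stage.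

## Further compounds

F1 | step 6 | (3S,4R)-8-(benzyloxy)-4-[4-(benzyloxy)-2-oxo-2H-pyran-6-yl]-3-hydroxy-3-phenyl-3,4-dihydronaphthalen-1(2H)-one | O=C1C[C@@](O)(c2ccccc2)[C@H](c2cc(OCc3ccccc3)cc(=O)o2)c2cccc(OCc3ccccc3)c21
F2 | step 4 | 4-(benzyloxy)-6-[(tributylstannyl)methyl]-2H-pyran-2-one | CCCC[Sn](CCCC)(CCCC)Cc1cc(OCc2ccccc2)cc(=O)o1
F3 | step 5 | 3-(benzyloxy)-2-(3-oxo-3-phenylpropanoyl)phenyl trifluoromethanesulfonate | O=C(CC(=O)c1ccccc1)c1c(OCc2ccccc2)cccc1OS(=O)(=O)C(F)(F)F
F4 | step 10 | 6-(4,5-dihydroxy-2-phenylnaphthalen-1-yl)-3-[(dimethylamino)methyl]-4-hydroxy-2H-pyran-2-one | CN(C)Cc1c(O)cc(-c2c(-c3ccccc3)cc(O)c3c(O)cccc23)oc1=O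
F5 | step 10 | 6-(4,5-dihydroxy-2-phenylnaphthalen-1-yl)-3-methylidene-2H-pyran-2,4(3H)-dione | C=C1C(=O)C=C(-c2c(-c3ccccc3)cc(O)c3c(O)cccc23)OC1=O
A1 | alternative 1 | di-tert-butyl 2-{3-[4-oxo-2-phenyl-2,5-bis(triethylsilyloxy)-1,2,3,4-tetrahydronaphthalen-1-yl]prop-2-ynoyl}-4-{3-[2-phenyl-4,5-bis(triethylsilyloxy)naphthalen-1-yl]prop-2-ynoyl}pentanedioate, tetralin centres as in 18 | O=C1C[C@](O[Si](CC)(CC)CC)(c2ccccc2)[C@@H](C#CC(=O)C(C(=O)OC(C)(C)C)CC(C(=O)OC(C)(C)C)C(=O)C#Cc2c(-c3ccccc3)cc(O[Si](CC)(CC)CC)c3c(O[Si](CC)(CC)CC)cccc23)c2cccc(O[Si](CC)(CC)CC)c21
A2 | alternative 1 | wailupemycin H tetrakis(triethylsilyl) ether (tertiary hydroxyl, tetralone phenol and both naphthalene hydroxyls silylated) | O=C1C[C@](O[Si](CC)(CC)CC)(c2ccccc2)[C@@H](c2cc(O)c(Cc3c(O)cc(-c4c(-c5ccccc5)cc(O[Si](CC)(CC)CC)c5c(O[Si](CC)(CC)CC)cccc45)oc3=O)c(=O)o2)c2cccc(O[Si](CC)(CC)CC)c21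
A3 | alternative 2 | 4-(benzyloxy)-6-[4-methoxy-2,6-dioxo-7-(3-phenyl-1,2-oxazol-5-yl)heptyl]-2H-pyran-2-one | COC(CC(=O)Cc1cc(-c2ccccc2)no1)CC(=O)Cc1cc(OCc2ccccc2)cc(=O)o1
A4 | alternative 2 | 4-(benzyloxy)-6-[3-hydroxy-2-(3-oxo-3-phenylpropanoyl)benzyl]-2H-pyran-2-one | O=C(CC(=O)c1ccccc1)c1c(O)cccc1Cc1cc(OCc2ccccc2)cc(=O)o1
A5 | alternative 2 | 4-(benzyloxy)-6-(4,5-dihydroxy-2-phenylnaphthalen-1-yl)-2H-pyran-2-one | O=c1cc(OCc2ccccc2)cc(-c2c(-c3ccccc3)cc(O)c3c(O)cccc23)o1
A6 | alternative 3 | 6-[5-(benzyloxy)-4-oxo-2-phenyl-2-(triethylsilyloxy)-1,2,3,4-tetrahydronaphthalen-1-yl]-2,2-dimethyl-4H-1,3-dioxin-4-one, tetralin centres as in 18 | O=C1C[C@](O[Si](CC)(CC)CC)(c2ccccc2)[C@@H](C2=CC(=O)OC(C)(C)O2)c2cccc(OCc3ccccc3)c21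
A7 | alternative 3 | acylketene 3-[5-(benzyloxy)-4-oxo-2-phenyl-2-(triethylsilyloxy)-1,2,3,4-tetrahydronaphthalen-1-yl]-3-oxoprop-1-en-1-one, tetralin centres as in 18 | O=C1C[C@](O[Si](CC)(CC)CC)(c2ccccc2)[C@@H](C(=O)C=C=O)c2cccc(OCc3ccccc3)c21
A8 | alternative 3 | 4-(benzyloxy)-6-[4,5-bis(benzyloxy)-2-phenylnaphthalen-1-yl]-3-[3,3-bis(trimethylsilyloxy)prop-2-en-1-yl]-2H-pyran-2-one | C[Si](C)(C)OC(O[Si](C)(C)C)=CCc1c(OCc2ccccc2)cc(-c2c(-c3ccccc3)cc(OCc3ccccc3)c3c(OCc4ccccc4)cccc23)oc1=O
A9 | alternative 3 | wailupemycin H with the tertiary hydroxyl as triethylsilyl ether and the tetralone phenol, both naphthalene hydroxyls and the hydroxyl of pyrone B as benzyl ethers | O=C1C[C@](O[Si](CC)(CC)CC)(c2ccccc2)[C@@H](c2cc(O)c(Cc3c(OCc4ccccc4)cc(-c4c(-c5ccccc5)cc(OCc5ccccc5)c5c(OCc6ccccc6)cccc45)oc3=O)c(=O)o2)c2cccc(OCc3ccccc3)c21
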